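The numbers in the tables were computed with made-up constants; scatter was added.

The meeting opened on a leftover: at 4.00 min the west run still held 58.5% of its starting material, and 1.36 M of its 1.9 M of reagent was not in target, yet target read 41.3% against 40.4% at 2.00 min.

| flask | starting material | reagent | second substrate | protic impurity | temperature | remark | time |
|---|---|---|---|---|---|---|---|
| west | 1.3 M | 1.9 M | 1 M | 0.10 M | 30 °C | run made earlier |  |
| south-east | 1.3 M | 1.9 M | 1 M | 0.10 M | 50 °C | run made earlier |  |
| summer | 2.0 M | 1.90 M | 1.00 M | 0.100 M | 35 °C |  | 3.0 min |
| dusk | 2.0 M | 1.90 M | 1.00 M | 0.100 M | 65 °C |  | 3.0 min |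

west run (percent of the starting material charged)

| time / min | target / % | starting material / % |
|---|---|---|
| 0.250 | 19.3 | 81.3 |
| 0.500 | 28.1 | 72.0 |
| 1.00 | 35.8 | 64.3 |
| 2.00 | 40.4 | 59.3 |
| 4.00 | 41.3 | 58.5 |

south-east run (percent of the starting material charged)

| time / s | target / % | starting material / % |
|---|---|---|
| 10.0 | 36.2 | 63.8 |
| 15.0 | 40.6 | 60.1 |
| 30.0 | 41.6 | 59.2 |
| 60.0 | 42.2 | 57.5 |
| 120 | 41.5 | 58.6 |

(each reading ± 0.5 percentage points)

- the flask that comes out highest in amount of target, in percent of the starting material charged, or "all alike" when all lie within 1.5 percentage points (summer / dusk / all alike)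
- target at the end, in percent of the starting material charged, summer
- target at the end, in percent of the starting material charged, dusk



The chair wrote on the board that early on the forward rate meets little opposition, but it falls as the charges are used while any backward rate grows with target. So she proposed watching one ratio: target over the product of starting material not turned into target and reagent not in target. In the west run this read 0.145 M⁻¹ at 0.250 min and climbed to 0.516 M⁻¹ at its last reading. She named this value the stopping ratio, an apparent equilibrium constant. The south-east run, though hotter, read 0.521 M⁻¹ at its last reading, within the scatter.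

A colleague added that west target moved just 0.9 percentage points after 2.00 min, and that both new flasks run longer than that and warmer than west, so they should have stopped by 3.0 min.

As minute-taker I solved x = ratio × (starting material charged − x) × (reagent charged − x) for the new charges. This gave 0.746 M, or 37.3%, in summer and in dusk alike.

The forecast had an equilibrium constant of about 0.56 per molar, a different value from mine. It expected 37% for summer, 37% for dusk, and all alike, holding that “the stopping point is essentially temperature-independent, while the rate is not”.

The simulation gave 37.3% for summer and 37.1% for dusk, so all alike, 0.20 points apart against a margin of 1.5 points.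

    second substrate + protic impurity → quenched substrate (k = 0.250 M⁻¹ s⁻¹, Ea = 62.0 kJ mol⁻¹)
    starting material + reagent ⇌ target (K = 0.710 M⁻¹, k = 0.0170 M⁻¹ s⁻¹, Ea = 72.0 kJ mol⁻¹, ΔH = −5.00 kJ mol⁻¹)
    reagent ⇌ dormant form (K = 0.280, k = 0.0260 s⁻¹, Ea = 90.0 kJ mol⁻¹, ΔH = −22.0 kJ mol⁻¹)
    second substrate + reagent ⇌ second product (K = 0.120 M⁻¹, k = 0.0650 M⁻¹ s⁻¹, Ea = 68.0 kJ mol⁻¹, ΔH = −26.0 kJ mol⁻¹)
    (constants at 35 °C)

Read from these results, the stopping ratio is 0.515 M⁻¹ in summer and 0.509 M⁻¹ in dusk. The neighbour of dusk holds 1.1 M of reagent, and the west ratio gives it 0.483 M of target, or 24.2%. That neighbour flask gave 24.0%, with 76% of its starting material still unbound.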